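**Strategy.** The route rests on cutting the exocyclic C3–CH2O bond of the oxolane ring (O1, C2 aryl, C3, C4 benzyl, C5). The ring is handled at the lactone level (C5 as C=O), so that C3=C4 of an (R)-butenolide is a radical acceptor. A Giese addition of the complete aroyloxymethyl radical joins both halves: the C2 aryl group sends the radical to the opposite face of C3 (2,3-trans) and the new C3 substituent then directs hydrogen-atom transfer to C4 from its far side (3,4-cis). One operation thus forms the bond and two stereocentres. Lactone deoxygenation and hydrogenolysis complete the synthesis.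

Key step: step 7

Remark: the ProPhenol antipode in step 1 is chosen so that the (S)-carbinol results, and the configuration of 3 is to be confirmed before it is carried on. Ring atoms of 13–16 are numbered as in the target oxolane (C5 is the former lactone carbonyl); butenolides 5 and 8 carry furan-2(5H)-one numbering, in which C5 is the aryl-bearing carbon.

**Step 1**
Reactants: 1 4-(benzyloxy)-3-methoxybenzaldehyde; 2 methyl propiolate
Product: 3 methyl (4S)-4-[4-(benzyloxy)-3-methoxyphenyl]-4-hydroxybut-2-ynoate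
Conditions: Me2Zn, ProPhenol ligand (cat.), Ph3P=O (cat.), PhMe, 0 °C
Reagents that add atoms: none
Why: Trost asymmetric alkynylation; the zinc alkynylide adds to the aldehyde inside the chiral dinuclear zinc–ProPhenol pocket, so the carbinol centre (future C2) is set by the catalyst.

**Step 2**
Reactants: 3 methyl (4S)-4-[4-(benzyloxy)-3-methoxyphenyl]-4-hydroxybut-2-ynoate
Product: 5 (5R)-5-[4-(benzyloxy)-3-methoxyphenyl]-3-(tributylstannyl)furan-2(5H)-one, via hydroxy stannyl enoate 4 (not isolated)
Conditions: Bu3SnH, Pd(PPh3)4 (cat.), THF, 0 °C → rt; then PPTS (cat.), CH2Cl2, rt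
Reagents that add atoms: tributyltin hydride CCCC[SnH](CCCC)CCCC
Why: Pd(0)-catalysed syn-hydrostannation of the ynoate should place tin α to the ester with ester and carbinol cis, so that lactonisation to the butenolide follows without touching the stereocentre (the descriptor changes only by CIP priority).

**Step 3**
Reactants: 6 [4-(benzyloxy)-3-methoxyphenyl]methanol
Product: 7 1-(benzyloxy)-4-(bromomethyl)-2-methoxybenzene
Conditions: PBr3, Et2O, 0 °C; used fresh
Reagents that add atoms: phosphorus tribromide BrP(Br)Br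
Why: Bromination of a benzylic alcohol with PBr3 through the phosphite ester and SN2 displacement by bromide.

**Step 4**
Reactants: 5 (5R)-5-[4-(benzyloxy)-3-methoxyphenyl]-3-(tributylstannyl)furan-2(5H)-one; 7 1-(benzyloxy)-4-(bromomethyl)-2-methoxybenzene
Product: 8 (5R)-5-[4-(benzyloxy)-3-methoxyphenyl]-3-[4-(benzyloxy)-3-methoxybenzyl]furan-2(5H)-one
Conditions: Pd2(dba)3 (cat.), AsPh3, THF, 55 °C
Reagents that add atoms: none
Why: Stille sp2–sp3 cross-coupling of an α-stannyl butenolide with a benzylic bromide under neutral conditions, which should leave the base-sensitive C5 stereocentre intact.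

**Step 5**
Reactants: 9 4-(benzyloxy)benzoic acid; 10 chloromethyl chlorosulfate
Product: 11 chloromethyl 4-(benzyloxy)benzoate
Conditions: NaHCO3, Bu4NHSO4 (cat.), CH2Cl2/H2O, 0 °C → rt
Reagents that add atoms: none
Why: Phase-transfer O-alkylation of the carboxylate, in which chlorosulfate is displaced in preference to chloride (SN2).

**Step 6**
Reactants: 11 chloromethyl 4-(benzyloxy)benzoate
Product: 12 iodomethyl 4-(benzyloxy)benzoate
Conditions: NaI, acetone, rt, dark
Reagents that add atoms: sodium iodide [Na+].[I-]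
Why: Finkelstein exchange driven by precipitation of NaCl gives the weak C–I bond needed for radical generation.

**Step 7**
Reactants: 8 (5R)-5-[4-(benzyloxy)-3-methoxyphenyl]-3-[4-(benzyloxy)-3-methoxybenzyl]furan-2(5H)-one; 12 iodomethyl 4-(benzyloxy)benzoate
Product: 13 {(2R,3S,4S)-2-[4-(benzyloxy)-3-methoxyphenyl]-4-[4-(benzyloxy)-3-methoxybenzyl]-5-oxooxolan-3-yl}methyl 4-(benzyloxy)benzoate
Conditions: 12 (excess), (Me3Si)3SiH (slow addition), Et3B/air, PhMe, 0 °C → rt
Reagents that add atoms: none
Why: Ethyl radicals from Et3B/O2 start a chain in which (Me3Si)3Si• abstracts iodine from 12; the aroyloxymethyl radical adds to the β-carbon of the butenolide (future oxolane C3) and the resulting tertiary lactone α-radical takes a hydrogen atom from the silane, which regenerates the silyl radical. The closest known reaction type is the Giese reaction of α-oxygenated alkyl radicals with butenolides. No ring is closed; the intact butenolide ring serves as the stereochemical template. The new C3 centre is controlled by the C2 aryl group, anti to which the radical should attack (2,3-trans), and the new C4 centre by the freshly installed C3 acyloxymethyl group, anti to which the bulky silane should deliver hydrogen (3,4-cis, the kinetic arrangement). The step needs β-regioselectivity, secured by conjugation with the lactone carbonyl, and addition ahead of premature reduction of the radical, secured by excess 12 and slow addition of the silane.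

**Step 8**
Reactants: 13 {(2R,3S,4S)-2-[4-(benzyloxy)-3-methoxyphenyl]-4-[4-(benzyloxy)-3-methoxybenzyl]-5-oxooxolan-3-yl}methyl 4-(benzyloxy)benzoate
Product: 14 {(2R,3S,4S)-2-[4-(benzyloxy)-3-methoxyphenyl]-4-[4-(benzyloxy)-3-methoxybenzyl]-5-hydroxyoxolan-3-yl}methyl 4-(benzyloxy)benzoate (anomeric mixture)
Conditions: Sia2BH (from BH3·THF and 2-methylbut-2-ene), THF, 0 °C → rt; then H2O
Reagents that add atoms: none
Why: Chemoselective lactone-to-lactol reduction with disiamylborane, a reagent that reduces γ-lactones but leaves ordinary esters alone, so the aryl ester and all stereocentres should survive.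

**Step 9**
Reactants: 14 {(2R,3S,4S)-2-[4-(benzyloxy)-3-methoxyphenyl]-4-[4-(benzyloxy)-3-methoxybenzyl]-5-hydroxyoxolan-3-yl}methyl 4-(benzyloxy)benzoate
Product: 15 {(2R,3S,4S)-2-[4-(benzyloxy)-3-methoxyphenyl]-4-[4-(benzyloxy)-3-methoxybenzyl]oxolan-3-yl}methyl 4-(benzyloxy)benzoate
Conditions: Et3SiH, BF3·OEt2, CH2Cl2, −78 → −40 °C
Reagents that add atoms: none
Why: Ionic reduction of the lactol (BF3-promoted oxocarbenium formation, hydride transfer from Et3SiH) turns C5 into a methylene group, so no stereocentre is created and the low temperature should spare the benzylic C2–O bond.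

**Step 10**
Reactants: 15 {(2R,3S,4S)-2-[4-(benzyloxy)-3-methoxyphenyl]-4-[4-(benzyloxy)-3-methoxybenzyl]oxolan-3-yl}methyl 4-(benzyloxy)benzoate
Product: 16 agastinol, [(2R,3S,4S)-2-(4-hydroxy-3-methoxyphenyl)-4-(4-hydroxy-3-methoxybenzyl)oxolan-3-yl]methyl 4-hydroxybenzoate
Conditions: H2 (1 atm), Pd/C, EtOAc–MeOH, rt, stopped at complete debenzylation
Reagents that add atoms: none
Why: Catalytic hydrogenolysis of the three benzyl aryl ethers, which should be faster than cleavage of the benzylic C2–O ring bond under these mild conditions.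

**Compound list**
1 | 4-(benzyloxy)-3-methoxybenzaldehyde | O=Cc1ccc(OCc2ccccc2)c(OC)c1 | starting material
2 | methyl propiolate | C#CC(=O)OC | starting material
3 | methyl (4S)-4-[4-(benzyloxy)-3-methoxyphenyl]-4-hydroxybut-2-ynoate | COC(=O)C#C[C@@H](O)c1ccc(OCc2ccccc2)c(OC)c1 | intermediate
4 | methyl (2E,4R)-4-[4-(benzyloxy)-3-methoxyphenyl]-4-hydroxy-2-(tributylstannyl)but-2-enoate | COC(=O)/C(=C\[C@@H](O)c1ccc(OCc2ccccc2)c(OC)c1)[Sn](CCCC)(CCCC)CCCC | intermediate (not isolated)
5 | (5R)-5-[4-(benzyloxy)-3-methoxyphenyl]-3-(tributylstannyl)furan-2(5H)-one | O=C1O[C@@H](c2ccc(OCc3ccccc3)c(OC)c2)C=C1[Sn](CCCC)(CCCC)CCCC | intermediate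
6 | [4-(benzyloxy)-3-methoxyphenyl]methanol | OCc1ccc(OCc2ccccc2)c(OC)c1 | starting material
7 | 1-(benzyloxy)-4-(bromomethyl)-2-methoxybenzene | BrCc1ccc(OCc2ccccc2)c(OC)c1 | intermediate
8 | (5R)-5-[4-(benzyloxy)-3-methoxyphenyl]-3-[4-(benzyloxy)-3-methoxybenzyl]furan-2(5H)-one | O=C1O[C@@H](c2ccc(OCc3ccccc3)c(OC)c2)C=C1Cc1ccc(OCc2ccccc2)c(OC)c1 | intermediate
9 | 4-(benzyloxy)benzoic acid | OC(=O)c1ccc(OCc2ccccc2)cc1 | starting material
10 | chloromethyl chlorosulfate | ClCOS(=O)(=O)Cl | starting material
11 | chloromethyl 4-(benzyloxy)benzoate | ClCOC(=O)c1ccc(OCc2ccccc2)cc1 | intermediate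
12 | iodomethyl 4-(benzyloxy)benzoate | ICOC(=O)c1ccc(OCc2ccccc2)cc1 | intermediate
13 | {(2R,3S,4S)-2-[4-(benzyloxy)-3-methoxyphenyl]-4-[4-(benzyloxy)-3-methoxybenzyl]-5-oxooxolan-3-yl}methyl 4-(benzyloxy)benzoate | COc1cc(C[C@@H]2C(=O)O[C@@H](c3ccc(OCc4ccccc4)c(OC)c3)[C@@H]2COC(=O)c2ccc(OCc3ccccc3)cc2)ccc1OCc1ccccc1 | intermediate
14 | {(2R,3S,4S)-2-[4-(benzyloxy)-3-methoxyphenyl]-4-[4-(benzyloxy)-3-methoxybenzyl]-5-hydroxyoxolan-3-yl}methyl 4-(benzyloxy)benzoate | COc1cc(C[C@@H]2C(O)O[C@@H](c3ccc(OCc4ccccc4)c(OC)c3)[C@@H]2COC(=O)c2ccc(OCc3ccccc3)cc2)ccc1OCc1ccccc1 | intermediate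
15 | {(2R,3S,4S)-2-[4-(benzyloxy)-3-methoxyphenyl]-4-[4-(benzyloxy)-3-methoxybenzyl]oxolan-3-yl}methyl 4-(benzyloxy)benzoate | COc1cc(C[C@@H]2CO[C@@H](c3ccc(OCc4ccccc4)c(OC)c3)[C@@H]2COC(=O)c2ccc(OCc3ccccc3)cc2)ccc1OCc1ccccc1 | intermediate
16 | agastinol | COc1cc(C[C@@H]2CO[C@@H](c3ccc(O)c(OC)c3)[C@@H]2COC(=O)c2ccc(O)cc2)ccc1O | target

**Totals.** Total step count: 10. Longest linear sequence: 7 steps (1, 2, 4, 7, 8, 9, 10).

**Steps most likely to fail**

Step 7. Hydrogen-atom transfer to the tertiary lactone radical may discriminate the two faces poorly, because the C2 aryl group sits on the face from which hydrogen must arrive; the chain may also be drained by premature reduction of the radical or by abstraction of the activated C–H bonds of 8. The fallback sets out from 3, 12 and 1 and comes back at 13; in it C4 is set by catalytic hydrogenation and not by radical hydrogen transfer. Semi-hydrogenation of 3 over Lindlar catalyst with lactonisation would give (5R)-5-[4-(benzyloxy)-3-methoxyphenyl]furan-2(5H)-one F1. Giese addition of 12 to F1 under the conditions of step 7, which then needs only attack anti to the aryl group, would give {(2R,3S)-2-[4-(benzyloxy)-3-methoxyphenyl]-5-oxooxolan-3-yl}methyl 4-(benzyloxy)benzoate F2. Enolisation with LiHMDS at −78 °C and addition of aldehyde 1 would give the aldol adduct F3, and MsCl/Et3N followed by DBU the (E)-benzylidene lactone F4. Hydrogenation over Rh/Al2O3, chosen to keep the benzyl ethers and the benzylic lactone C–O bond, should add H2 to the exocyclic alkene from the face opposite the C3 substituent and give 13.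

Step 9. BF3 may ionise the benzylic C2–O bond as well as the lactol, which in the presence of the silane leads to ring opening and over-reduction; the oxocarbenium ion may also equilibrate with the enol ether and epimerise C4. The fallback sets out from 14 and comes back at 15, avoiding any combination of Lewis acid and hydride. NaBH4 in THF/MeOH at 0 °C would reduce the open-chain aldehyde form of 14 to (2S,3S)-2-[(R)-[4-(benzyloxy)-3-methoxyphenyl](hydroxy)methyl]-3-[4-(benzyloxy)-3-methoxybenzyl]-4-hydroxybutyl 4-(benzyloxy)benzoate F5. Catalytic camphorsulfonic acid in CH2Cl2 should then close the oxolane by attack of the primary hydroxyl on the C2 benzylic cation, with the 2,3-trans arrangement expected as the favoured outcome, to give 15.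

Step 8. The hindered lactone may react slowly, so that longer times or more reagent erode the selectivity over the aryl ester or push the reduction on to the diol. The fallback sets out from 13 and comes back at 15, giving up the ester on purpose and restoring it at the end. LiAlH4 in THF would reduce both carbonyl groups and give (2S,3S)-2-[4-(benzyloxy)-3-methoxybenzyl]-3-[(R)-[4-(benzyloxy)-3-methoxyphenyl](hydroxy)methyl]butane-1,4-diol F6. Catalytic camphorsulfonic acid should close the ring through the C2 benzylic cation (only the hydroxyl of the C4 side arm can form a five-membered ring; the C3 hydroxymethyl would give an oxetane) to give {(2R,3S,4S)-2-[4-(benzyloxy)-3-methoxyphenyl]-4-[4-(benzyloxy)-3-methoxybenzyl]oxolan-3-yl}methanol F7. Esterification of F7 with acid 9 (DCC, DMAP, CH2Cl2) would give 15.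

**Further compounds**
F1 | step 7 | (5R)-5-[4-(benzyloxy)-3-methoxyphenyl]furan-2(5H)-one | O=C1O[C@@H](c2ccc(OCc3ccccc3)c(OC)c2)C=C1
F2 | step 7 | {(2R,3S)-2-[4-(benzyloxy)-3-methoxyphenyl]-5-oxooxolan-3-yl}methyl 4-(benzyloxy)benzoate | O=C1O[C@@H](c2ccc(OCc3ccccc3)c(OC)c2)[C@H](COC(=O)c2ccc(OCc3ccccc3)cc2)C1
F3 | step 7 | {(2R,3S)-2-[4-(benzyloxy)-3-methoxyphenyl]-4-{[4-(benzyloxy)-3-methoxyphenyl](hydroxy)methyl}-5-oxooxolan-3-yl}methyl 4-(benzyloxy)benzoate (aldol adduct, mixture at the two new centres) | O=C1O[C@@H](c2ccc(OCc3ccccc3)c(OC)c2)[C@H](COC(=O)c2ccc(OCc3ccccc3)cc2)C1C(O)c1ccc(OCc2ccccc2)c(OC)c1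
F4 | step 7 | {(2R,3S,4E)-2-[4-(benzyloxy)-3-methoxyphenyl]-4-[4-(benzyloxy)-3-methoxybenzylidene]-5-oxooxolan-3-yl}methyl 4-(benzyloxy)benzoate | O=C1O[C@@H](c2ccc(OCc3ccccc3)c(OC)c2)[C@H](COC(=O)c2ccc(OCc3ccccc3)cc2)/C1=C\c1ccc(OCc2ccccc2)c(OC)c1
F5 | step 9 | (2S,3S)-2-[(R)-[4-(benzyloxy)-3-methoxyphenyl](hydroxy)methyl]-3-[4-(benzyloxy)-3-methoxybenzyl]-4-hydroxybutyl 4-(benzyloxy)benzoate | COc1cc(C[C@H](CO)[C@@H](COC(=O)c2ccc(OCc3ccccc3)cc2)[C@@H](O)c2ccc(OCc3ccccc3)c(OC)c2)ccc1OCc1ccccc1
F6 | step 8 | (2S,3S)-2-[4-(benzyloxy)-3-methoxybenzyl]-3-[(R)-[4-(benzyloxy)-3-methoxyphenyl](hydroxy)methyl]butane-1,4-diol | COc1cc(C[C@H](CO)[C@@H](CO)[C@@H](O)c2ccc(OCc3ccccc3)c(OC)c2)ccc1OCc1ccccc1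
F7 | step 8 | {(2R,3S,4S)-2-[4-(benzyloxy)-3-methoxyphenyl]-4-[4-(benzyloxy)-3-methoxybenzyl]oxolan-3-yl}methanol | COc1cc(C[C@@H]2CO[C@@H](c3ccc(OCc4ccccc4)c(OC)c3)[C@@H]2CO)ccc1OCc1ccccc1
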